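**Retrosynthetic overview**
1. Target 10 (two free phenols) ← hydrogenolysis of the bis(benzyl ether) 9. No ring is formed in the route; both benzene rings are bought.
2. 9 ← C2–C3 bond by Ir-catalysed hydrogen-borrowing alkylation of methyl ketone 2 (supplies C1 and C2) with primary alcohol 6 (supplies C3–C9 and the second arene). C3 enters as CH2OH and passes through aldehyde and enone before the borrowed hydrogen is returned.
3. Enabling feature: the C1 carbonyl sits on a benzene ring whose two ortho carbons (C2′ and C6′) both carry oxygen. This ring twists out of the C=O plane and shields C1 from metal hydride, while the C2 methyl stays enolisable. The unbranched C3–C9 chain lets C3 be a plain primary alcohol carbon.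
4. 2 ← O-benzylation of commercial 2′-hydroxy-6′-methoxyacetophenone 1.
5. 6 ← hydroboration of hept-6-en-1-ol 3 and B-alkyl Suzuki–Miyaura coupling with 1-(benzyloxy)-4-bromobenzene 4.

Key step: step 3

Remark: the target has no stereocentre and no stereogenic double bond, so it is achiral and no enantioselective step is needed.

**Step 1**
Reactants: 1 1-(2-hydroxy-6-methoxyphenyl)ethan-1-one
Product: 2 1-[2-(benzyloxy)-6-methoxyphenyl]ethan-1-one
Conditions: BnBr, K2CO3, DMF, 60 °C
Reagents that add atoms: benzyl bromide, BrCc1ccccc1
Why: Williamson ether synthesis; carbonate in DMF breaks the phenol–ketone hydrogen bond and the phenoxide should be benzylated on oxygen, leaving the methyl ketone untouched.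

**Step 2**
Reactants: 3 hept-6-en-1-ol; 4 1-(benzyloxy)-4-bromobenzene
Product: 6 7-[4-(benzyloxy)phenyl]heptan-1-ol, via bis(9-BBN) adduct 5 (not isolated)
Conditions: 9-BBN (2.5 equiv), THF, 0 °C to rt; then 4, Pd(dppf)Cl2 (3 mol%), 3 M aq. NaOH, THF, 65 °C
Reagents that add atoms: none
Why: Anti-Markovnikov hydroboration of the terminal alkene (the second equivalent of borane is consumed by the free hydroxyl as a borinate) followed by B-alkyl Suzuki–Miyaura coupling with the aryl bromide; aqueous base frees the alcohol again, and the benzyl ether is inert to Pd(0) and base.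

**Step 3**
Reactants: 2 1-[2-(benzyloxy)-6-methoxyphenyl]ethan-1-one (1.5 equiv); 6 7-[4-(benzyloxy)phenyl]heptan-1-ol
Product: 9 1-[2-(benzyloxy)-6-methoxyphenyl]-9-[4-(benzyloxy)phenyl]nonan-1-one, via aldehyde 7 (not isolated), via enone 8 (not isolated)
Conditions: [Cp*IrCl2]2 (2 mol%), KOH (1 equiv), toluene, 85 °C, Ar, sealed tube
Reagents that add atoms: none
Why: Cp*Ir(III) dehydrogenates the alkoxide of 6 by β-hydride elimination to aldehyde 7 and an iridium hydride; KOH then drives the crossed aldol condensation of the C2 methyl enolate of 2 with 7 to enone 8, which creates the C2–C3 bond as C=C, and the iridium hydride returns the borrowed hydrogen by conjugate reduction of 8 to 9, with water as the only by-product. The closest known reaction type is the iridium-catalysed hydrogen-borrowing α-alkylation of aryl methyl ketones with primary alcohols, which is established for di-ortho-substituted aryl ketones. No ring is closed and no stereocentre is formed; the E geometry of 8 is erased by the reduction. The step needs alkylation at C2 instead of reduction of the C1 carbonyl, crossed instead of self-condensation of the aldehyde, and mono- instead of dialkylation at C2. The first is secured by the two ortho oxygen substituents (C2′–OBn and C6′–OMe), which twist the ring out of the carbonyl plane and shield C1 from the hydride; the second by the low stationary concentration of 7 and the excess of 2; the third by the faster enolisation and condensation of the CH3 group of 2 compared with the CH2 group of 9.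

**Step 4**
Reactants: 9 1-[2-(benzyloxy)-6-methoxyphenyl]-9-[4-(benzyloxy)phenyl]nonan-1-one
Product: 10 1-(2-hydroxy-6-methoxyphenyl)-9-(4-hydroxyphenyl)nonan-1-one
Conditions: H2 (1 atm), 10% Pd/C, EtOAc/EtOH, rt
Reagents that add atoms: none
Why: Catalytic hydrogenolysis should cleave both aryl benzyl ethers; the methyl ether is inert, and the di-ortho-substituted ketone, hydrogen-bonded to the freed phenol, should resist reduction under neutral low-pressure conditions.

**Compound list**
1 | 1-(2-hydroxy-6-methoxyphenyl)ethan-1-one (2′-hydroxy-6′-methoxyacetophenone) | COc1cccc(O)c1C(C)=O | starting material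
2 | 1-[2-(benzyloxy)-6-methoxyphenyl]ethan-1-one | COc1cccc(OCc2ccccc2)c1C(C)=O | intermediate
3 | hept-6-en-1-ol | C=CCCCCCO | starting material
4 | 1-(benzyloxy)-4-bromobenzene | Brc1ccc(OCc2ccccc2)cc1 | starting material
5 | 9-{7-[(9-borabicyclo[3.3.1]nonan-9-yl)oxy]heptyl}-9-borabicyclo[3.3.1]nonane (bis(9-BBN) adduct, not isolated) | C(CCCCCCOB1C2CCCC1CCC2)B1C2CCCC1CCC2 | intermediate
6 | 7-[4-(benzyloxy)phenyl]heptan-1-ol | OCCCCCCCc1ccc(OCc2ccccc2)cc1 | intermediate
7 | 7-[4-(benzyloxy)phenyl]heptanal (not isolated) | O=CCCCCCCc1ccc(OCc2ccccc2)cc1 | intermediate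
8 | (E)-1-[2-(benzyloxy)-6-methoxyphenyl]-9-[4-(benzyloxy)phenyl]non-2-en-1-one (not isolated) | COc1cccc(OCc2ccccc2)c1C(=O)/C=C/CCCCCCc1ccc(OCc2ccccc2)cc1 | intermediate
9 | 1-[2-(benzyloxy)-6-methoxyphenyl]-9-[4-(benzyloxy)phenyl]nonan-1-one | COc1cccc(OCc2ccccc2)c1C(=O)CCCCCCCCc1ccc(OCc2ccccc2)cc1 | intermediate
10 | 1-(2-hydroxy-6-methoxyphenyl)-9-(4-hydroxyphenyl)nonan-1-one | COc1cccc(O)c1C(=O)CCCCCCCCc1ccc(O)cc1 | target

**Step count**
Total steps: 4. Longest linear sequence: 3 steps (step 1 or step 2, then steps 3 and 4).

**Steps most likely to fail**

Step 3. Self-condensation of the transient aldehyde may outrun the crossed condensation with the hindered ketone enolate, or the product may be alkylated a second time at C2. Fallback: setting out from 6, Appel iodination (I2, PPh3, imidazole, CH2Cl2, 0 °C to rt) should give 1-(benzyloxy)-4-(7-iodoheptyl)benzene F1. The lithium enolate of 2 (LDA, THF, −78 °C, then DMPU; enolate in excess to limit dialkylation) is then alkylated with F1 at −78 to 0 °C in an SN2 reaction, and the sequence rejoins the route at 9.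

Step 2. The free hydroxyl may consume the borane, and slow transmetalation of the alkylborane may let protodeboronation, β-hydride elimination and reduction of the aryl bromide take over. Fallback: setting out from 4, copper-free Sonogashira coupling with hept-6-yn-1-ol (OCCCCCC#C; PdCl2(MeCN)2, XPhos, Cs2CO3, MeCN, 80 °C) should give 7-[4-(benzyloxy)phenyl]hept-6-yn-1-ol F2. Saturation of the alkyne over a catalyst that spares aryl benzyl ethers (H2, PtO2 or Pd/C poisoned with Ph2S, EtOAc, rt) then returns to the route at 6.

Step 4. The aryl ketone may be over-reduced to the benzylic alcohol or the methylene compound before the hindered ortho benzyl ether is fully cleaved. Fallback: setting out from 9, non-reductive Lewis-acid debenzylation with BCl3 and pentamethylbenzene as cation scavenger (CH2Cl2, −78 °C, MeOH quench) should remove both benzyl groups at a temperature where the methyl ether is left intact. It arrives directly at 10 and makes no new compound (F0).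

**Further compounds**
F1 | step 3 | 1-(benzyloxy)-4-(7-iodoheptyl)benzene | ICCCCCCCc1ccc(OCc2ccccc2)cc1
F2 | step 2 | 7-[4-(benzyloxy)phenyl]hept-6-yn-1-ol | OCCCCCC#Cc1ccc(OCc2ccccc2)cc1
F0 | step 4 | none | none
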